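**Strategy.** The benzoic acid ring carries, on adjacent carbons C1 and C6, the carboxyl carbon and the benzylic carbon C1', with the C2 oxygen next to C1. This 1,2-dicarbon pattern beside an oxygen is disconnected to 3,5-bis(benzyloxy)benzyne and dibenzyl malonate. Fluoride unmasks the aryne from an ortho-silyl aryl triflate, and insertion into the malonate C–C bond forges C6–C1' and C1–CO2Bn in one operation, the C2 benzyloxy group steering the regiochemistry. The aliphatic ester then becomes an aldehyde, C2' is set by allylboration, the chain carrying C12' from (R)-propylene oxide is joined by cross-metathesis, and one hydrogenation unveils the target.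

Key step: step 4

Remark: ring atoms are numbered as in the target (C1 carboxyl, C2 and C4 oxygen, C6 side chain) and chain atoms C1'–C13'; the target is read as 2'S,12'R; 3,5-bis(benzyloxy)phenol is taken to be purchasable.

Step 1
Reactants: 1 3,5-bis(benzyloxy)phenol
Product: 2 3,5-bis(benzyloxy)-2-bromophenol
Conditions: NBS (1.0 equiv), i-Pr2NH (10 mol%), CH2Cl2, −78 → 0 °C
Reagents that add atoms: N-bromosuccinimide, O=C1CCC(=O)N1Br
Why: Electrophilic aromatic bromination in which the amine-mediated, hydrogen-bond-directed NBS protocol should deliver bromine ortho to the free hydroxyl (C2, between OH and OBn) in preference to C4 between the two benzyloxy groups.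

Step 2
Reactants: 2 3,5-bis(benzyloxy)-2-bromophenol
Product: 3 [3,5-bis(benzyloxy)-2-bromophenoxy]trimethylsilane
Conditions: HMDS (1.5 equiv), THF, 65 °C; evaporation, crude used directly
Reagents that add atoms: hexamethyldisilazane, C[Si](C)(C)N[Si](C)(C)C
Why: O-silylation of a phenol with HMDS is driven by loss of ammonia and should give the moisture-sensitive silyl ether cleanly without salts.

Step 3
Reactants: 3 [3,5-bis(benzyloxy)-2-bromophenoxy]trimethylsilane
Product: 6 3,5-bis(benzyloxy)-2-(trimethylsilyl)phenyl trifluoromethanesulfonate, via aryllithium 4 (not isolated), via lithium ortho-silylphenoxide 5 (not isolated)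
Conditions: n-BuLi (1.1 equiv), THF, −100 → −80 °C; then Tf2O (1.2 equiv), −100 → −78 °C
Reagents that add atoms: trifluoromethanesulfonic anhydride, O=S(=O)(OS(=O)(=O)C(F)(F)F)C(F)(F)F
Why: Bromine–lithium exchange followed by the anionic 1,3 O→C silyl shift (retro-Brook rearrangement) should place the silyl group on carbon and leave a lithium phenoxide that is trapped as the triflate, while the benzyl ethers are inert at this temperature.

Step 4
Reactants: 6 3,5-bis(benzyloxy)-2-(trimethylsilyl)phenyl trifluoromethanesulfonate; 7 dibenzyl malonate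
Product: 10 benzyl 2,4-bis(benzyloxy)-6-(2-benzyloxy-2-oxoethyl)benzoate, via 3,5-bis(benzyloxy)benzyne 8 (not isolated), via benzocyclobutenoxide 9 (not isolated)
Conditions: KF (3 equiv), 18-crown-6 (3 equiv), 7 (1.5 equiv), THF, 0 °C → rt, slow addition of 6
Reagents that add atoms: none
Why: Fluoride attacks the trimethylsilyl group of 6 and triflate leaves, giving aryne 8; the potassium enolate of 7 adds to the aryne carbon remote from the C2 benzyloxy group (future C6), so that the aryl anion sits at future C1, where the inductively withdrawing neighbouring oxygen and the distortion of the aryne both favour it. The aryl anion closes onto a malonate ester carbonyl (4-exo-trig) to give the four-membered alkoxide 9, which reopens by C–C cleavage to the ester-stabilised benzylic anion, and this is protonated by fresh malonate so that the base is regenerated. The closest known reaction type is the insertion of arynes into the C–C sigma bond of malonates and beta-keto esters (aryne acyl-alkylation), applied here to a 3-alkoxyaryne. No ring of the product is closed and no stereocentre is formed. The selectivities needed are the site of attack on the unsymmetrical aryne, secured by the C2 benzyloxy group, and ring closure of the aryl anion ahead of its protonation, favoured by the intramolecular ester, the aprotic medium and slow release of the aryne.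

Step 5
Reactants: 10 benzyl 2,4-bis(benzyloxy)-6-(2-benzyloxy-2-oxoethyl)benzoate
Product: 11 benzyl 2,4-bis(benzyloxy)-6-(2-oxoethyl)benzoate
Conditions: i-Bu2AlH (1.1 equiv), CH2Cl2, −78 °C; MeOH, then aq. KNaC4H4O6
Reagents that add atoms: none
Why: Partial ester reduction through an aluminium hemiacetal that is stable at −78 °C should stop at the aldehyde, and the hydride should attack only the unhindered arylacetic ester because the aryl ester is shielded by its two ortho substituents.

Step 6
Reactants: 11 benzyl 2,4-bis(benzyloxy)-6-(2-oxoethyl)benzoate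
Product: 12 benzyl 2,4-bis(benzyloxy)-6-[(2S)-2-hydroxypent-4-en-1-yl]benzoate
Conditions: (−)-Ipc2BOMe (1.3 equiv), allylmagnesium bromide (1.2 equiv), Et2O, −78 °C → rt; then 11, −78 °C; MeOH, pH 7 phosphate buffer, 30% H2O2, 0 °C → rt
Reagents that add atoms: allylmagnesium bromide, C=CC[Mg]Br
Why: Brown allylboration through a chair-like six-membered transition state, in which the isopinocampheyl groups derived from (+)-α-pinene direct the allyl group to the Si face of the aldehyde, should set C2' as S, and the buffered oxidative work-up releases the alcohol without the free alkoxide that could lactonise onto the aryl ester.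

Step 7
Reactants: 12 benzyl 2,4-bis(benzyloxy)-6-[(2S)-2-hydroxypent-4-en-1-yl]benzoate
Product: 13 benzyl 2-[(2S)-2-acetoxypent-4-en-1-yl]-4,6-bis(benzyloxy)benzoate
Conditions: Ac2O, pyridine, DMAP (5 mol%), CH2Cl2, 0 °C
Reagents that add atoms: acetic anhydride, CC(=O)OC(C)=O
Why: DMAP-catalysed acylation installs the C2' acetate of the target at once, which removes any later chance of lactonisation and does not touch the stereocentre.

Step 8
Reactants: 14 7-bromohept-1-ene; 15 (R)-propylene oxide
Product: 17 (2R)-dec-9-en-2-ol, via hept-6-enylmagnesium bromide 16 (not isolated)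
Conditions: Mg, THF, rt → 40 °C; then CuI (10 mol%), 15, −30 → 0 °C; aq. NH4Cl
Reagents that add atoms: none
Why: Copper-catalysed Grignard opening of a terminal epoxide occurs by SN2 attack at the unsubstituted CH2, so the stereocentre of 15 is not involved and becomes C12' with R configuration.

Step 9
Reactants: 17 (2R)-dec-9-en-2-ol
Product: 18 (2R)-dec-9-en-2-yl acetate
Conditions: Ac2O, pyridine, DMAP (5 mol%), CH2Cl2, rt
Reagents that add atoms: acetic anhydride, CC(=O)OC(C)=O
Why: Standard DMAP-catalysed acetylation of a secondary alcohol proceeds with retention at carbon.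

Step 10
Reactants: 13 benzyl 2-[(2S)-2-acetoxypent-4-en-1-yl]-4,6-bis(benzyloxy)benzoate; 18 (2R)-dec-9-en-2-yl acetate
Product: 19 benzyl 2,4-bis(benzyloxy)-6-[(2S,4E,12R)-2,12-diacetoxytridec-4-en-1-yl]benzoate
Conditions: second-generation Grubbs catalyst (H2IMes)(PCy3)Cl2Ru=CHPh (5 mol%), 18 (3 equiv), CH2Cl2, 40 °C
Reagents that add atoms: none
Why: Olefin cross-metathesis of two unhindered terminal alkenes is driven by loss of ethene, the excess of the simple partner should suppress homodimerisation of 13, and the alkene geometry is irrelevant because the double bond is hydrogenated next.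

Step 11
Reactants: 19 benzyl 2,4-bis(benzyloxy)-6-[(2S,4E,12R)-2,12-diacetoxytridec-4-en-1-yl]benzoate
Product: 20 2-[(2S,12R)-2,12-diacetoxytridecyl]-4,6-dihydroxybenzoic acid (target)
Conditions: H2 (1 atm), 10% Pd/C, EtOAc, rt
Reagents that add atoms: none
Why: Heterogeneous hydrogenation should saturate the C4'=C5' bond and hydrogenolyse the two benzyl ethers and the benzyl ester in one neutral operation, which spares the acetates and both stereocentres and avoids the acid or heat that would decarboxylate the 2,4-dihydroxybenzoic acid.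

**Compound list**

1 | 3,5-bis(benzyloxy)phenol | Oc1cc(OCc2ccccc2)cc(OCc2ccccc2)c1 | starting material
2 | 3,5-bis(benzyloxy)-2-bromophenol | Oc1cc(OCc2ccccc2)cc(OCc2ccccc2)c1Br | intermediate
3 | [3,5-bis(benzyloxy)-2-bromophenoxy]trimethylsilane | C[Si](C)(C)Oc1cc(OCc2ccccc2)cc(OCc2ccccc2)c1Br | intermediate
4 | [2,4-bis(benzyloxy)-6-(trimethylsilyloxy)phenyl]lithium | [Li]c1c(O[Si](C)(C)C)cc(OCc2ccccc2)cc1OCc1ccccc1 | intermediate
5 | lithium 3,5-bis(benzyloxy)-2-(trimethylsilyl)phenolate | [Li+].[O-]c1cc(OCc2ccccc2)cc(OCc2ccccc2)c1[Si](C)(C)C | intermediate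
6 | 3,5-bis(benzyloxy)-2-(trimethylsilyl)phenyl trifluoromethanesulfonate | C[Si](C)(C)c1c(OCc2ccccc2)cc(OCc2ccccc2)cc1OS(=O)(=O)C(F)(F)F | intermediate
7 | dibenzyl malonate | O=C(CC(=O)OCc1ccccc1)OCc1ccccc1 | starting material
8 | 3,5-bis(benzyloxy)benzyne | O(Cc1ccccc1)C1=CC(OCc2ccccc2)=CC#C1 | intermediate
9 | potassium 2,4,8-tris(benzyloxy)-7-(benzyloxycarbonyl)bicyclo[4.2.0]octa-1,3,5-trien-8-olate (transient, configuration undefined) | [K+].[O-]C1(OCc2ccccc2)C(C(=O)OCc2ccccc2)c2cc(OCc3ccccc3)cc(OCc3ccccc3)c21 | intermediate
10 | benzyl 2,4-bis(benzyloxy)-6-(2-benzyloxy-2-oxoethyl)benzoate | O=C(Cc1cc(OCc2ccccc2)cc(OCc2ccccc2)c1C(=O)OCc1ccccc1)OCc1ccccc1 | intermediate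
11 | benzyl 2,4-bis(benzyloxy)-6-(2-oxoethyl)benzoate | O=CCc1cc(OCc2ccccc2)cc(OCc2ccccc2)c1C(=O)OCc1ccccc1 | intermediate
12 | benzyl 2,4-bis(benzyloxy)-6-[(2S)-2-hydroxypent-4-en-1-yl]benzoate | O[C@@H](CC=C)Cc1cc(OCc2ccccc2)cc(OCc2ccccc2)c1C(=O)OCc1ccccc1 | intermediate
13 | benzyl 2-[(2S)-2-acetoxypent-4-en-1-yl]-4,6-bis(benzyloxy)benzoate | CC(=O)O[C@@H](CC=C)Cc1cc(OCc2ccccc2)cc(OCc2ccccc2)c1C(=O)OCc1ccccc1 | intermediate
14 | 7-bromohept-1-ene | C=CCCCCCBr | starting material
15 | (R)-propylene oxide | C[C@@H]1CO1 | starting material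
16 | hept-6-en-1-ylmagnesium bromide | C=CCCCCC[Mg]Br | intermediate
17 | (2R)-dec-9-en-2-ol | C=CCCCCCC[C@@H](C)O | intermediate
18 | (2R)-dec-9-en-2-yl acetate | C=CCCCCCC[C@@H](C)OC(C)=O | intermediate
19 | benzyl 2,4-bis(benzyloxy)-6-[(2S,4E,12R)-2,12-diacetoxytridec-4-en-1-yl]benzoate | CC(=O)O[C@@H](C/C=C/CCCCCC[C@@H](C)OC(C)=O)Cc1cc(OCc2ccccc2)cc(OCc2ccccc2)c1C(=O)OCc1ccccc1 | intermediate
20 | 2-[(2S,12R)-2,12-diacetoxytridecyl]-4,6-dihydroxybenzoic acid | CC(=O)O[C@@H](CCCCCCCCC[C@@H](C)OC(C)=O)Cc1cc(O)cc(O)c1C(=O)O | target

**Total step count:** 11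
**Longest linear sequence:** 9 steps (steps 1–7, 10 and 11)

**Steps most likely to fail**

Step 4. The aryl anion may be protonated before it closes onto the ester, which gives simple arylation of the malonate instead of insertion. The product anion may also be arylated a second time, or the enolate may attack the other aryne carbon. The fallback leaves aryne chemistry and builds the same substitution pattern by directed carboxylation and cross-coupling, setting out from 2 and rejoining at 11. Treatment of 2 with n-BuLi (2.2 equiv, THF, −78 °C) and CO2 should give 2,4-bis(benzyloxy)-6-hydroxybenzoic acid F1. Alkylation of the carboxylate (BnBr, KHCO3, DMF) should give benzyl 2,4-bis(benzyloxy)-6-hydroxybenzoate F2. Tf2O and pyridine should give benzyl 2,4-bis(benzyloxy)-6-(trifluoromethylsulfonyloxy)benzoate F3. Stille coupling with allyltributylstannane (Pd(PPh3)4, LiCl, DMF, 90 °C) should give benzyl 2-allyl-4,6-bis(benzyloxy)benzoate F4. Dihydroxylation and cleavage of the alkene (OsO4 cat., NaIO4, 2,6-lutidine, dioxane–water) should then give aldehyde 11, so that step 5 is no longer needed.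

Step 6. The new C2' oxygen may attack the neighbouring aryl ester during work-up and lactonise to a dihydroisocoumarin. The enolisable arylacetaldehyde may also condense with itself, or the facial selectivity may be too low. The fallback sets out from 11 and returns to 12, and it replaces the stoichiometric chiral borane and its oxidative work-up by a chiral Lewis acid catalyst with an achiral allyl donor (Keck allylation). The conditions are (S)-BINOL (20 mol%), (i-PrO)4Ti (10 mol%), 4 Å molecular sieves and allyltributylstannane in CH2Cl2 at −20 °C, quenched with aqueous NaHCO3. This should give the same Si-face addition, no boron residue and no basic peroxide; no new compound is formed.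

Step 5. The reduction may run on to the primary alcohol, which can cyclise onto the aryl ester, or it may stop short of full conversion. The fallback sets out from 10 and rejoins at 11 through an acyl derivative that cannot be over-reduced. Saponification of the unhindered ester alone (LiOH 1.2 equiv, THF–water, 0 °C) should give 2-[3,5-bis(benzyloxy)-2-(benzyloxycarbonyl)phenyl]acetic acid F5. Coupling with N,O-dimethylhydroxylamine hydrochloride (EDC·HCl, i-Pr2NEt, CH2Cl2) should give benzyl 2,4-bis(benzyloxy)-6-{2-[methoxy(methyl)amino]-2-oxoethyl}benzoate F6. Reduction with Cp2Zr(H)Cl (THF, rt), which spares esters, should then give 11.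

**Further compounds**

F1 | step 4 | 2,4-bis(benzyloxy)-6-hydroxybenzoic acid | OC(=O)c1c(O)cc(OCc2ccccc2)cc1OCc1ccccc1
F2 | step 4 | benzyl 2,4-bis(benzyloxy)-6-hydroxybenzoate | O=C(OCc1ccccc1)c1c(O)cc(OCc2ccccc2)cc1OCc1ccccc1
F3 | step 4 | benzyl 2,4-bis(benzyloxy)-6-(trifluoromethylsulfonyloxy)benzoate | O=C(OCc1ccccc1)c1c(OS(=O)(=O)C(F)(F)F)cc(OCc2ccccc2)cc1OCc1ccccc1
F4 | step 4 | benzyl 2-allyl-4,6-bis(benzyloxy)benzoate | C=CCc1cc(OCc2ccccc2)cc(OCc2ccccc2)c1C(=O)OCc1ccccc1
F0 | step 6 | none | none
F5 | step 5 | 2-[3,5-bis(benzyloxy)-2-(benzyloxycarbonyl)phenyl]acetic acid | OC(=O)Cc1cc(OCc2ccccc2)cc(OCc2ccccc2)c1C(=O)OCc1ccccc1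
F6 | step 5 | benzyl 2,4-bis(benzyloxy)-6-{2-[methoxy(methyl)amino]-2-oxoethyl}benzoate | CON(C)C(=O)Cc1cc(OCc2ccccc2)cc(OCc2ccccc2)c1C(=O)OCc1ccccc1
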